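The earlier runs and the new flask were generated by integration with made-up constants; scatter was added.

Reading a flask by its charge is the trap: substrate meets the reagent standing beside it at that moment, not the reagent in the recipe.

| flask | substrate | reagent | temperature | remark | time |
|---|---|---|---|---|---|
| south-east | 0.050 M | 0.125 M | 30 °C | run made earlier |  |
| east | 0.050 M | 0.084 M | 41 °C | run made earlier |  |
| north | 0.050 M | 0.19 M | 30 °C | run made earlier |  |
| grey | 0.050 M | 0.125 M (fed, over 8.0 min) | 35 °C | all else is in the flask from the start; the feed brings no volume worth counting | 10 min |
| green | 0.050 M | 0.125 M (fed, over 8.0 min) |  | the addition at 5 °C, then warmed to 35 °C; the feed brings no volume worth counting | 10 min |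
| blue | 0.050 M | 0.125 M |  | everything together at the start at 5 °C, warmed to 35 °C at 8.0 min | 10 min |
| ochre | 0.050 M | 0.125 M (in portions, 2, over 8.0 min) | 35 °C | first portion at the start, last at 8.0 min | 10 min |
| red | 0.050 M (fed, over 8.0 min) | 0.125 M | 35 °C | all else is in the flask from the start; the feed brings no volume worth counting | 10 min |
| amber | 0.050 M (fed, over 50 s) | 0.125 M | 35 °C | all else is in the flask from the start; the feed brings no volume worth counting | 10 min |

| run | time / min | isomer of the product / % | target / % |
|---|---|---|---|
| south-east | 0.833 | 11.6 | 4.6 |
| south-east | 1.50 | 18.8 | 7.6 |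
| south-east | 2.50 | 27.1 | 13.1 |
| south-east | 3.00 | 30.7 | 14.3 |
| south-east | 4.00 | 36.3 | 17.6 |
| south-east | 5.00 | 41.0 | 20.9 |
| south-east | 6.00 | 44.1 | 23.9 |
| east | 0.500 | 11.3 | 9.4 |
| east | 1.50 | 22.7 | 26.5 |
| east | 3.00 | 31.4 | 39.2 |
| east | 4.00 | 33.9 | 45.0 |
| east | 6.00 | 36.3 | 50.9 |
| east | 8.00 | 38.5 | 53.4 |
| east | 10.0 | 38.6 | 55.0 |
| north | 0.500 | 10.4 | 2.0 |
| north | 1.50 | 27.9 | 8.0 |
| north | 3.00 | 43.0 | 12.9 |
| north | 4.00 | 50.7 | 15.8 |
| north | 6.00 | 60.0 | 20.8 |
| north | 8.00 | 66.4 | 20.9 |
| north | 10.0 | 69.1 | 23.8 |

(readings scatter by 0.5 percentage points)

- in percentages every species weighs as the substrate in it: one side product counts as two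
- for target the idle adduct is counted in
- steps under discussion: substrate <-> tautomer; substrate + reagent -> isomer of the product; reagent + tautomer -> target; substrate + target -> side product; reagent + target <-> idle adduct

- which flask leads in amount of isomer of the product, in percent of the substrate charged ("all alike" within 1.5 percentage points) (grey / green / blue / ochre / red / amber / all alike)
- how much isomer of the product is there at the end, in percent of the substrate charged: grey
- how much isomer of the product is there at the end, in percent of the substrate charged: green
- how much isomer of the product is there at the end, in percent of the substrate charged: blue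
- how much isomer of the product is there at the end, in percent of the substrate charged: ochre
- how much isomer of the product is there at the end, in percent of the substrate charged: red
- how much isomer of the product is there at the end, in percent of the substrate charged: amber

Apart from the side product, substrate has two exits: with reagent straight to isomer of the product, or through tautomer to target. If reagent catches tautomer as it forms, the ratio of isomer to target equals R/R*, a selectivity factor. Here R is the reagent standing and R* the crossover level. For R a hand estimate takes the charge less what mid-conversion has used, with idle adduct left out of the count. At 30 °C the south-east run at 6.00 min then reads R* = 0.0585 M and the north run at 10.0 min reads 0.0574 M; the east run, at 41 °C and 10.0 min, reads 0.0863 M. A straight line in the logarithm against temperature, through the south-east and east readings, gives R* = 0.0698 M at 35 °C, the reagent concentration at which both exits run equally fast.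

The tautomer exit has a constant k, the substrate's logarithmic loss rate times target's share of what reacted: 0.0667 min⁻¹ from the south-east run, 0.227 min⁻¹ from the east run, so 0.116 min⁻¹ on the same line.

Amber, its substrate in within 50 s, is nearly a batch flask. With complete conversion assumed, its R at mid-conversion is 0.100 M, the pseudo-first-order loss of substrate is reckoned at 0.283 min⁻¹, and the estimate leaves 5.91% unreacted at 10 min. Amber's isomer then comes to 55.4%. The weak link is that complete conversion: counting the substrate actually spent lifts R to 0.101 M and amber's isomer to 55.7%, my own figure.

Grey's reagent, averaged over the feed, is 0.0625 M even before any use, less than R*. Red has amber's reagent charge in the flask from the start, but its substrate arrives on average at 4.00 min. Green and blue get 2.00 min at 35 °C, less than the 3.53 min reckoned as the lifetime of substrate in amber.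

The forecast puts amber first with 56%, between 52% and 60%, then red at 48%, blue at 38%, ochre at 35.5%, green at 34% and grey at 30%: “Amber, nearly batch, gives about 56% and leads”.

The flask that leads is amber with 55.0% of isomer; red ends at 47.6%, blue 36.3%, green 33.0%, ochre 32.9%, grey 26.7%.

    substrate ⇌ tautomer (K = 2.90, k = 0.00210 s⁻¹, Ea = 95.0 kJ mol⁻¹, ΔH = −33.0 kJ mol⁻¹)
    substrate + reagent → isomer of the product (k = 0.0320 M⁻¹ s⁻¹, Ea = 67.0 kJ mol⁻¹)
    reagent + tautomer → target (k = 2.50 M⁻¹ s⁻¹, Ea = 57.0 kJ mol⁻¹)
    substrate + target → side product (k = 0.0120 M⁻¹ s⁻¹, Ea = 74.0 kJ mol⁻¹)
    reagent + target ⇌ idle adduct, settled at all times (K = 20.0 M⁻¹, ΔH = −38.0 kJ mol⁻¹)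
    (constants at 35 °C)

At 10.0 min amber holds 54% of its reagent charge, 0.0679 M, close to R*, and the rate at which amber's reagent makes isomer stands to the rate at which it makes target at a ratio of 1.0. For a neighbour of amber with another reagent charge, R* plus the reagent spent at mid-conversion, both exits equal, puts isomer level with target at a charge of 0.0924 M; the simulated charge at which the two stand level at the end, all forms of target counted, is 0.0917 M.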